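**Assumptions.** (S)-β-methyl-δ-valerolactone and 5-iodopent-1-yne are commercially available. The C9 epimer formed in Step 9 is separated by chromatography. The CO2Me group is installed last, because no allowed starting material contains it.

## Retrosynthetic overview
1. Target ← aryl bromide **12** by Pd-catalysed methoxycarbonylation, with acetate cleavage in the same pot.
2. **12** ← acyclic dienyne **11** in one HAT-initiated radical cascade. Ring B forms first (tertiary C9 radical, 6-endo onto the E-trisubstituted alkene), then ring A (tertiary C5 radical, 6-exo-dig onto the terminal alkyne). This sets C9, C10, C5 and the exocyclic CH2 together.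
3. **11** ← Negishi coupling of E-vinyl iodide **9** with a pent-4-ynylzinc reagent. **9** comes from carboalumination of terminal alkyne **7**.
4. The aryl-CH2 bond comes from an aromatic Claisen rearrangement of the 4-bromophenyl ether **6**. C8 (S) comes from (S)-β-methyl-δ-valerolactone (**1**).

## Route

**Step 1**
Reactants: **1** (S)-4-methyloxan-2-one
Product: **2** methyl (3R)-5-bromo-3-methylpentanoate
Conditions: AcBr, MeOH, 0 °C → 65 °C (HBr generated in situ)
Reagents that add atoms: HBr (Br); MeOH (CO)
Why: Bromide opens the lactone at the alkyl C–O bond (SN2) with concomitant Fischer esterification, and the remote C3 stereocentre is untouched (the descriptor changes from S to R only because Br outranks the ester carbon in CIP priority).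

**Step 2**
Reactants: **2**
Product: **3** methyl (3S)-5-bromo-3-methyl-2-methylidenepentanoate
Conditions: LDA, THF, −78 °C; then CH2=NMe2⁺ I⁻; then MeI, then DBU, rt (one pot)
Reagents that add atoms: Eschenmoser's salt, C=[N+](C)C.[I-] (supplies the =CH2 carbon)
Why: Ester-enolate Mannich aminomethylation followed by quaternisation and elimination (Eschenmoser α-methylenation); the stereocentre is β to the enolate carbon and is not epimerised.

**Step 3**
Reactants: **3**
Product: **4** (3S)-5-bromo-3-methyl-2-methylidenepentan-1-ol
Conditions: DIBAL-H (2.2 equiv), CH2Cl2, −78 °C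
Reagents that add atoms: none
Why: DIBAL-H delivers 1,2-reduction of the acrylate ester to the allylic alcohol, leaving the alkene and primary C–Br intact.

**Step 4**
Reactants: **4**; **5** 4-bromophenol
Product: **6** 1-bromo-4-{[(3S)-5-bromo-3-methyl-2-methylidenepentyl]oxy}benzene
Conditions: DIAD, PPh3, THF, 0 °C → rt
Reagents that add atoms: none
Why: Mitsunobu O-arylation; the 2-substituted allyl system has identical termini, so SN2 and SN2′ give the same constitution.

**Step 5**
Reactants: **6**
Product: **7** 1-bromo-4-{[(3S)-3-methyl-2-methylidenehept-6-yn-1-yl]oxy}benzene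
Conditions: LiC≡CH·H2NCH2CH2NH2, DMSO, rt
Reagents that add atoms: lithium acetylide–ethylenediamine, [Li]C#C (adds C≡CH)
Why: SN2 displacement of the unhindered primary alkyl bromide (alkyne installation); the aryl bromide and allyl ether are inert.

**Step 6**
Reactants: **7**
Product: **8** 4-bromo-2-[(3S)-3-methyl-2-methylidenehept-6-yn-1-yl]phenyl acetate
Conditions: Ac2O (5 equiv), NaOAc (cat.), o-Cl2C6H4, 190 °C, sealed tube, 2 h
Reagents that add atoms: acetic anhydride, CC(=O)OC(C)=O (adds the acetyl group)
Why: Aromatic Claisen [3,3] rearrangement moves the allyl terminus to the free ortho carbon to give Ar–CH2–C(=CH2)R, and Ac2O traps the phenol as the acetate so it cannot act as an H-atom donor in Step 9.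

**Step 7**
Reactants: **8**
Product: **9** 4-bromo-2-[(3S,6E)-7-iodo-3,6-dimethyl-2-methylidenehept-6-en-1-yl]phenyl acetate
Conditions: Me3Al (3 equiv), Cp2ZrCl2 (0.2 equiv), CH2Cl2, 0 °C → rt; then I2, THF, −30 °C
Reagents that add atoms: trimethylaluminium, C[Al](C)C (adds CH3); iodine, II (adds I)
Why: Negishi Zr-catalysed syn-methylalumination of the terminal alkyne sets the trisubstituted alkene E, and iodinolysis of the C–Al bond proceeds with retention.

**Step 8**
Reactants: **9**; **10** 5-iodopent-1-yne
Product: **11** 4-bromo-2-[(3S,6E)-3,6-dimethyl-2-methylidenedodec-6-en-11-yn-1-yl]phenyl acetate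
Conditions: **10**, Zn dust, LiCl, THF, 50 °C (forms C#CCCC[Zn]I); then **9**, Pd(dppf)Cl2 (5 mol%), THF, 25 °C
Reagents that add atoms: none beyond numbered reactant **10**; the zinc reagent is made in situ
Why: Negishi sp2–sp3 coupling keeps the alkene geometry; the vinyl iodide reacts in preference to the aryl bromide, and the alkylzinc tolerates the terminal alkyne and aryl acetate.

**Step 9**
Reactants: **11**
Product: **12** 4-bromo-2-{[decalinyl]methyl}phenyl acetate, the trans-decalin carrying C8-Me, C9-Me/CH2Ar, C5-Me and exocyclic =CH2
Conditions: Fe(acac)3 (1.0 equiv), PhSiH3 (3 equiv), EtOH (0.01 M), 60 °C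
Reagents that add atoms: none (net addition of H2)
Why: Proposed new method: Fe–H hydrogen-atom transfer to the 1,1-disubstituted alkene gives a tertiary C9 radical that closes ring B by chair-like 6-endo attack on the E-trisubstituted alkene (C8-Me equatorial, C9-Me axial and syn to the angular methyl, C9–C10 bond formed, tertiary C5 radical), which closes ring A by 6-exo-dig attack on the alkyne with trans ring fusion, and the exocyclic vinyl radical takes H from PhSiH3/EtOH to give the =CH2. The closest known chemistry is HAT-initiated radical polyene cyclisation and Ti(III) radical cascades that terminate on alkynes. The C9 epimer (near 1:1 at this centre) is expected as the main by-product.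

**Step 10**
Reactants: **12**
Product: **13** dictyoceratin C
Conditions: Pd(OAc)2 (5 mol%), dppf (10 mol%), CO (5 atm), K2CO3 (3 equiv), MeOH/DMF 1:1, 90 °C
Reagents that add atoms: carbon monoxide, [C-]#[O+]; methanol, CO (together give CO2Me)
Why: Pd-catalysed alkoxycarbonylation of the aryl bromide (para to the oxygen) gives the methyl ester, and K2CO3/MeOH removes the acetate in the same pot to free the phenol; no stereocentre is touched.

## Compound list
1 | (S)-4-methyloxan-2-one | O=C1C[C@@H](C)CCO1 | starting material
2 | methyl (3R)-5-bromo-3-methylpentanoate | COC(=O)C[C@@H](C)CCBr | intermediate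
3 | methyl (3S)-5-bromo-3-methyl-2-methylidenepentanoate | C=C(C(=O)OC)[C@@H](C)CCBr | intermediate
4 | (3S)-5-bromo-3-methyl-2-methylidenepentan-1-ol | C=C(CO)[C@@H](C)CCBr | intermediate
5 | 4-bromophenol | Oc1ccc(Br)cc1 | starting material
6 | 1-bromo-4-{[(3S)-5-bromo-3-methyl-2-methylidenepentyl]oxy}benzene | C=C(COc1ccc(Br)cc1)[C@@H](C)CCBr | intermediate
7 | 1-bromo-4-{[(3S)-3-methyl-2-methylidenehept-6-yn-1-yl]oxy}benzene | C=C(COc1ccc(Br)cc1)[C@@H](C)CCC#C | intermediate
8 | 4-bromo-2-[(3S)-3-methyl-2-methylidenehept-6-yn-1-yl]phenyl acetate | C=C(Cc1cc(Br)ccc1OC(C)=O)[C@@H](C)CCC#C | intermediate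
9 | 4-bromo-2-[(3S,6E)-7-iodo-3,6-dimethyl-2-methylidenehept-6-en-1-yl]phenyl acetate | C=C(Cc1cc(Br)ccc1OC(C)=O)[C@@H](C)CC/C(C)=C/I | intermediate
10 | 5-iodopent-1-yne | C#CCCCI | starting material
11 | 4-bromo-2-[(3S,6E)-3,6-dimethyl-2-methylidenedodec-6-en-11-yn-1-yl]phenyl acetate | C=C(Cc1cc(Br)ccc1OC(C)=O)[C@@H](C)CC/C(C)=C/CCCC#C | intermediate
12 | 4-bromo-2-{[decalinyl]methyl}phenyl acetate (cascade product) | C=C1CCC[C@H]2[C@](C)(Cc3cc(Br)ccc3OC(C)=O)[C@@H](C)CC[C@]12C | intermediate
13 | dictyoceratin C | C=C1CCC[C@H]2[C@](C)(Cc3cc(C(=O)OC)ccc3O)[C@@H](C)CC[C@]12C | target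

## Totals
- Total steps: 10.
- Longest linear sequence: 10 (1 → 2 → 3 → 4 → 6 → 7 → 8 → 9 → 11 → 12 → 13). 4-Bromophenol (**5**) enters at Step 4 and 5-iodopent-1-yne (**10**) at Step 8.

## Three steps most likely to fail
1. **Step 9 (radical cascade).** The C9 epimer is likely near 1:1 because CH3 and CH2Ar have similar axial preference. Premature reduction of the C9 radical, a 5-exo side path, and over-reduction of the product alkene are also possible. *Fallback (different approach):* build ring A first from 2-methylcyclohex-2-enone. Add the C9 tertiary radical (HAT from the aryl-allyl fragment carrying a CH2CH2OTs chain) to the enone, close ring B by KOtBu enolate alkylation, and install the =CH2 by Ph3P=CH2 methylenation of the ring-A ketone.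
2. **Step 6 (Claisen in Ac2O at 190 °C).** The terminal alkyne and the 1,1-disubstituted alkene may undergo thermal ene-type side reactions. *Fallback (different approach):* convert **4** to its allylic methyl carbonate, couple it with 2-acetoxy-5-bromophenylboronic ester under Pd(0) in an allyl–aryl Suzuki-type coupling, then continue from the alkyl bromide with Step 5.
3. **Step 2 (α-methylenation with LDA in the presence of the primary C–Br).** Competing E2 elimination or enolate alkylation could lower the yield. *Fallback (different approach):* α-methylenate lactone **1** itself (cyclic enolate), reduce it with LiAlH4 to the diol, then differentiate the homoallylic alcohol (TBDPS protection, Appel bromination of the allylic alcohol is avoided by protecting first) to reach **4** by a different order of events.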